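## Structural features

Target 28 is a single 14-membered carbocycle (C1–C14) with a methyl ester on C1, methyl groups on C7 and C11, and on C4 an eight-carbon side chain (C15–C19 plus three methyl groups) that is a skipped diene. The ring holds three trisubstituted alkenes: the enoate C1=C2 (E, ester trans to C3, so C14 and C3 are cis) and the E alkenes C7=C8 and C11=C12. The side chain adds the E alkene C15=C16 and the terminal C18=C19. C4 is the only stereocentre (R). It is tertiary, allylic to C15=C16 and has no neighbouring stereocentre to relay from, so it must come from an enantioselective reaction and must then be kept away from conditions that move double bonds. The fragile elements are the doubly allylic C–H bonds (C17 in all compounds, C4 as long as C5=C6 is present), the enoate as an acceptor and, in the intermediates, an alkenyl iodide. The real difficulty is the combination of an entropically costly 14-membered ring closure with four trisubstituted alkenes of fixed geometry and one isolated stereocentre. The key step uses the only saturated two-carbon stretch of the ring, C5–C6, between C4 and the methyl-bearing sp2 carbon C7: C5=C6 is a vinyl group on C4 in the open chain, and C6–C7 is made by sp3–sp2 cross-coupling so that the C7=C8 geometry is taken over from an alkenyl iodide.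

## Logic of the disconnections

**28 to 26 (through 27).** The ring bond C6–C7 is cut. It lies far from the ester, does not touch C4, and on one side ends in a CH2 that can come from a terminal alkene and on the other in an sp2 carbon that can carry iodine. The gain is an open chain in which every alkene and the stereocentre already exist and in which no protecting group is needed. The demand is hydroboration of one alkene out of six, ring closure faster than chain growth, and retention at C7. A check of 26 against 28 shows the same connectivity apart from C6–C7, the same alkene geometries and the same spatial arrangement at C4. The label changes from S to R only because C5 is ranked differently once it is no longer vinylic, so no structure needs correcting. The one refinement is operational: 27 is made at normal concentration and fed slowly to the catalyst, because hydroboration is too slow at the dilution the ring closure needs.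

**26 to 13 and 25.** The double bond C1=C2 is cut by carbonyl olefination. This divides the molecule into two halves of thirteen carbons each and lets a stabilised ylide set the enoate geometry. The demand is E selectivity with an α-substituted ylide and neutral conditions that leave C4 and the alkenyl iodide alone.

**25 to 22 and 5.** The bond C1–C14 is cut as an alkylation of the ylide carbon. The gain is that the ester, C1 and phosphorus come from one commercial reagent. The demand is SN2 at a homoallylic carbon without elimination, with the alkenyl iodide as a spectator.

**22 to 20 (through 21).** C7–I and C8–H are removed to leave the alkyne C7≡C8. The gain is that the sensitive alkenyl iodide appears only after the organozinc chemistry. The demand is syn addition with the metal on the methyl-bearing carbon and no reaction at C11=C12 or at the C–Cl bond.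

**20 to 17 and 18 (through 19).** The bond C10–C11 is cut as an sp3–sp2 coupling. Both partners are five-carbon units with the same carbon skeleton. The demand is retention at C11 and a catalyst that leaves the alkyl chloride untouched.

**17 and 18 to 14 (17 through 16 and 15).** Only functional-group changes remain: C–Cl or C–I from C–OH, and for 16 addition of H and I across the alkyne of 14. One starting material therefore supplies C7–C10 and C11–C14 with their methyl groups.

**13 to 11 (through 12).** The C2 aldehyde is traced back to an ester and this to a malonate. The demand is loss of one ester group and a partial reduction without disturbing the 1,4-diene around C4.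

**11 to 9 and 10.** The bond C3–C4 is cut as a branched-selective allylic alkylation. It creates C4 enantioselectively, and its by-product, the vinyl group C5=C6, is the handle needed for the first disconnection. The demand is attack at C4 and not at C6 or at the far diene terminus, with high facial control by the ligand.

**9 to 4 and 5 (through 8, 7 and 6).** The C4=C5 double bond of the dienyl unit is cut by olefination of an enal. The carbonate and the alcohol are functional-group changes. The demand is E selectivity and avoidance of base that would draw C17–H into conjugation.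

**4 to 1 and 2 (through 3).** C16–C17 and the C15–methyl bond are cut. Syn methylmetalation of the alkyne fixes the E geometry of C15=C16, and the allyl unit is attached at the metal-bearing carbon. The demand is regiospecific carbometalation and coupling at the unsubstituted terminus of the prenyl unit.

## Other disconnections considered

**Alternative 1:** The cut is C4–C5, made as a ring contraction.

- **Forward step.** The 18-membered lactone A2 (acyl carbon on C5, ring oxygen on C16, E alkene C4=C15) would be converted with LiN(SiMe3)2 and Me3SiCl into its silyl ketene acetal. Ireland–Claisen rearrangement would give acid A1: C4–C5 forms, O–C16 breaks and the alkene moves to C15=C16.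
- **In its favour.** Lactonisation to an 18-membered ring is easier than closing a 14-membered ring through a C–C bond, and the rearrangement is unimolecular and needs no dilution; on both counts it is better than the chosen plan. It also makes a C–C bond, C4 and the C15=C16 geometry in one step.
- **Against it.** The configuration at C4 would depend on that at C16; on a chair model (16S)-A2 is needed. C3–H in A2 lies between two alkenes and is γ to the ester, so the strong base may deprotonate there. The carboxyl group on C5 must afterwards be removed by radical decarboxylation, which costs two more operations.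
- **Comparison.** Structurally, the chosen plan never makes C4 a reacting centre, whereas here it is the reacting centre. In step economy the alternative needs an enantiopure C16 carbinol, a macrolactonisation and a decarboxylation, so it is longer.

**Alternative 2:** The cut is C1–C14.

- **Forward step.** The open-chain β-keto ester A4 (ketone on C2, primary iodide on C14) would be cyclised with Cs2CO3 in acetonitrile at high dilution to the cyclic β-keto ester A3.
- **In its favour.** The nucleophile is a stabilised enolate formed reversibly by a mild base. No palladium or borane is involved and nothing is air-sensitive; here it is better than the chosen plan. C4 and all alkenes are spectators, which is equal to the chosen plan. A4 could be reached from 12 by a two-carbon acylation.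
- **Against it.** O-alkylation and elimination at the homoallylic iodide compete. The C2 ketone must afterwards be turned into the E enoate (enol triflation and palladium-catalysed reduction with formate, or reduction and dehydration), which adds at least two steps and a geometry problem inside the ring. The C6–C7 bond and the E C7=C8 alkene still have to be made in the open chain, most likely by the same kind of cross-coupling.
- **Comparison.** The dilution requirement is equal. In the chosen plan the ring closure delivers the target itself with the enoate geometry already fixed by an open-chain Wittig reaction, so it is shorter by about three steps.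

**Alternative 3:** The cut is C5–C6.

- **Forward step.** The open-chain nitro carbonate A6 would be treated with Pd(PPh3)4. Zerovalent palladium ionises the allylic carbonate to an allyl complex over C6–C8, and the C5 nitronate, formed by the released methoxide, attacks C6 to give the nitro carbocycle A5 (Tsuji–Trost-type macrocyclisation).
- **In its favour.** Conditions are neutral and the base is generated only as the electrophile forms. Such closures tolerate higher concentration than a cross-coupling, which is a point where it is better. A nitromethyl group on C4 could come from an asymmetric conjugate addition that also sets C4, which is equal in stereochemical economy.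
- **Against it.** Attack at C8 would give a 12-membered ring. The E geometry of C7=C8 can be lost by syn–anti exchange in the allyl complex, whereas in the chosen plan it is locked by oxidative addition with retention. The reacting carbon is directly next to C4. The nitronate is ambident, and A5 can lose HNO2 toward C4 or C6. Removal of a secondary nitro group with Bu3SnH is sluggish.
- **Comparison.** The alternative needs at least one uncertain extra step after ring closure and an extra functional group before it. The chosen plan needs neither.

Key step: step 15

Assumption: the (Sa,S,S) phosphoramidite is taken to give (R)-11, by analogy with the sense of induction known for aryl- and alkenyl-substituted allylic carbonates. If the sense proves opposite, the (Ra,R,R) ligand is used with no other change.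

## Route

Step 1
Reactants: 1 prop-2-yn-1-ol (propargyl alcohol); 2 1-bromo-3-methylbut-2-ene (prenyl bromide)
Product: 4 (2E)-2,6-dimethylhepta-2,5-dien-1-ol, via alkenylalane 3 (not isolated)
Conditions: Me3Al (3 equiv), Cp2ZrCl2 (0.25 equiv), ClCH2CH2Cl, 0 °C to rt; then 2 (1.2 equiv), Pd(PPh3)4 (3 mol%), THF, rt; aqueous work-up
Reagents that add atoms: trimethylaluminium, C[Al](C)C
Why: Zirconium-catalysed methylalumination (Negishi carboalumination) of the aluminium alkoxide of 1 adds methyl and aluminium syn with aluminium on the terminal carbon, which fixes the E geometry of C15=C16 in 3. Palladium-catalysed coupling of the alkenylalane with the allylic bromide goes with retention at the alkenyl carbon and at the unsubstituted allyl terminus, so the prenyl unit is attached without transposition.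

Step 2
Reactants: 4 (2E)-2,6-dimethylhepta-2,5-dien-1-ol; 5 methyl (triphenyl-λ5-phosphanylidene)acetate
Product: 7 methyl (2E,4E)-4,8-dimethylnona-2,4,7-trienoate, via dienal 6 (not isolated)
Conditions: activated MnO2 (10 equiv), 5 (1.3 equiv), CH2Cl2, rt
Reagents that add atoms: none
Why: MnO2 oxidises the allylic alcohol to enal 6, which is trapped as it forms by the stabilised ylide (tandem oxidation–Wittig reaction), so the base-sensitive skipped dienal is never handled. Stabilised ylides give the E enoate.

Step 3
Reactants: 7 methyl (2E,4E)-4,8-dimethylnona-2,4,7-trienoate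
Product: 8 (2E,4E)-4,8-dimethylnona-2,4,7-trien-1-ol
Conditions: iBu2AlH (2.3 equiv), CH2Cl2, −78 °C to 0 °C; aq. potassium sodium tartrate
Reagents that add atoms: none
Why: 1,2-Reduction of a conjugated ester by iBu2AlH gives the allylic alcohol and does not affect alkene geometry.

Step 4
Reactants: 8 (2E,4E)-4,8-dimethylnona-2,4,7-trien-1-ol
Product: 9 (2E,4E)-4,8-dimethylnona-2,4,7-trien-1-yl methyl carbonate
Conditions: ClCO2Me, pyridine, CH2Cl2, 0 °C
Reagents that add atoms: methyl chloroformate, COC(=O)Cl
Why: Acylation of the primary allylic alcohol gives the linear methyl carbonate, which is the leaving group for iridium-catalysed allylic substitution and the internal source of methoxide.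

Step 5
Reactants: 9 (2E,4E)-4,8-dimethylnona-2,4,7-trien-1-yl methyl carbonate; 10 dimethyl propanedioate (dimethyl malonate)
Product: 11 dimethyl 2-[(3R,4E)-4,8-dimethylnona-1,4,7-trien-3-yl]propanedioate
Conditions: [Ir(cod)Cl]2 (2 mol%), L (4 mol%), 1,5,7-triazabicyclo[4.4.0]dec-5-ene (8 mol%), 10 (1.3 equiv), THF, rt; L = (Sa)-(1,1′-binaphthalene-2,2′-diyl) N,N-bis[(S)-1-phenylethyl]phosphoramidite
Reagents that add atoms: none
Why: Iridium-catalysed asymmetric allylic alkylation: the cyclometalated iridium–phosphoramidite complex ionises the carbonate, and malonate, deprotonated by the released methoxide, attacks the substituted allyl terminus, which creates C4 and leaves C5=C6 as a vinyl group. The ligand controls the face of attack and so sets C4 (R in 11); the far diene terminus is trisubstituted and does not compete.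

Step 6
Reactants: 11 dimethyl 2-[(3R,4E)-4,8-dimethylnona-1,4,7-trien-3-yl]propanedioate
Product: 12 methyl (3S,4E)-3-ethenyl-4,8-dimethylnona-4,7-dienoate
Conditions: NaCl (1.5 equiv), H2O (2 equiv), DMSO, 150 °C
Reagents that add atoms: none
Why: Krapcho dealkoxycarbonylation removes one ester group under nearly neutral conditions, so the doubly allylic C4–H is not touched. The descriptor changes from R to S only because the ranking of the substituents changes.

Step 7
Reactants: 12 methyl (3S,4E)-3-ethenyl-4,8-dimethylnona-4,7-dienoate
Product: 13 (3S,4E)-3-ethenyl-4,8-dimethylnona-4,7-dienal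
Conditions: iBu2AlH (1.05 equiv), CH2Cl2, −78 °C; MeOH quench, aq. potassium sodium tartrate
Reagents that add atoms: none
Why: Partial reduction by iBu2AlH at low temperature stops at the aluminium hemiacetal, which gives the aldehyde on work-up. C4 is β to the carbonyl and cannot epimerise by enolisation.

Step 8
Reactants: 14 pent-3-yn-1-ol
Product: 16 (3E)-4-iodopent-3-en-1-ol, via alkenylzirconocene 15 (not isolated)
Conditions: iBu2AlH (1.0 equiv), THF, 0 °C; Cp2Zr(H)Cl (1.5 equiv), THF, rt to 40 °C; I2 (1.6 equiv), THF, −78 °C to 0 °C
Reagents that add atoms: iodine, II
Why: Hydrozirconation adds Zr–H syn across the alkyne once the hydroxyl group is masked as its aluminium alkoxide. With a slight excess of Cp2Zr(H)Cl the adducts equilibrate toward zirconium on the less hindered, methyl-bearing carbon (15), and iodinolysis with retention gives the (E)-2-iodoalkene.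

Step 9
Reactants: 16 (3E)-4-iodopent-3-en-1-ol
Product: 17 (2E)-5-chloro-2-iodopent-2-ene
Conditions: PPh3, N-chlorosuccinimide, CH2Cl2, 0 °C to rt
Reagents that add atoms: N-chlorosuccinimide, O=C1CCC(=O)N1Cl
Why: Appel-type chlorination converts the primary alcohol into the chloride by SN2 on the alkoxyphosphonium ion. A chloride is chosen because it survives the organozinc, palladium and zirconium hydride steps and is activated later by iodide.

Step 10
Reactants: 14 pent-3-yn-1-ol
Product: 18 5-iodopent-2-yne
Conditions: I2, PPh3, imidazole, CH2Cl2, 0 °C to rt
Reagents that add atoms: iodine, II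
Why: Appel iodination of the primary alcohol; the internal alkyne is inert.

Step 11
Reactants: 18 5-iodopent-2-yne; 17 (2E)-5-chloro-2-iodopent-2-ene
Product: 20 (6E)-9-chloro-6-methylnon-6-en-2-yne, via alkylzinc iodide 19 (not isolated)
Conditions: Zn dust (activated with BrCH2CH2Br and Me3SiCl), LiCl, THF, 40 °C; then 17 (0.8 equiv), PdCl2(dppf) (3 mol%), THF, rt
Reagents that add atoms: none
Why: Zinc inserts into the primary C–I bond to give 19, and Negishi sp3–sp2 coupling with the alkenyl iodide goes with retention of the E geometry. PdCl2(dppf) suppresses β-hydride elimination, and neither the zinc reagent nor the catalyst touches the alkyl chloride.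

Step 12
Reactants: 20 (6E)-9-chloro-6-methylnon-6-en-2-yne
Product: 22 (2E,6E)-9-chloro-2-iodo-6-methylnona-2,6-diene, via alkenylzirconocene 21 (not isolated)
Conditions: Cp2Zr(H)Cl (1.6 equiv), THF, rt to 45 °C; I2, THF, −78 °C to 0 °C
Reagents that add atoms: iodine, II
Why: Hydrozirconation–iodination as in step 8: the alkyne reacts far faster than the trisubstituted alkene, thermodynamic control places zirconium on the methyl-bearing carbon (21), and iodinolysis with retention gives the second (E)-2-iodoalkene. The alkyl chloride is inert to Cp2Zr(H)Cl.

Step 13
Reactants: 22 (2E,6E)-9-chloro-2-iodo-6-methylnona-2,6-diene; 5 methyl (triphenyl-λ5-phosphanylidene)acetate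
Product: 25 methyl (5E,9E)-10-iodo-6-methyl-2-(triphenyl-λ5-phosphanylidene)undeca-5,9-dienoate, via diiodide 23 (not isolated), via phosphonium iodide 24 (not isolated)
Conditions: NaI (1.5 equiv), 5 (2.2 equiv), MeCN, reflux; filtration of the phosphonium by-product
Reagents that add atoms: none
Why: Finkelstein exchange gives the primary iodide 23, which alkylates the α-carbon of the stabilised ylide by SN2 to phosphonium salt 24. A second equivalent of 5 deprotonates 24 (transylidation) and leaves the α-substituted ylide 25; the alkenyl iodide cannot undergo SN2.

Step 14
Reactants: 13 (3S,4E)-3-ethenyl-4,8-dimethylnona-4,7-dienal; 25 methyl (5E,9E)-10-iodo-6-methyl-2-(triphenyl-λ5-phosphanylidene)undeca-5,9-dienoate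
Product: 26 methyl (2E,5S,6E)-5-ethenyl-2-[(3E,7E)-8-iodo-4-methylnona-3,7-dien-1-yl]-6,10-dimethylundeca-2,6,9-trienoate
Conditions: toluene, 90 °C
Reagents that add atoms: none
Why: The Wittig reaction of an α-substituted stabilised ylide with an unhindered aldehyde gives the trisubstituted enoate with the ester trans to C3 (E). The conditions are neutral, so C4 and the alkenyl iodide are untouched.

Step 15
Reactants: 26 methyl (2E,5S,6E)-5-ethenyl-2-[(3E,7E)-8-iodo-4-methylnona-3,7-dien-1-yl]-6,10-dimethylundeca-2,6,9-trienoate
Product: 28 methyl (1E,4R,7E,11E)-7,11-dimethyl-4-[(2E)-6-methylhepta-2,5-dien-2-yl]cyclotetradeca-1,7,11-triene-1-carboxylate, via B-alkyl-9-BBN 27 (not isolated)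
Conditions: 9-BBN (1.5 equiv), THF, 0 °C to rt; then slow addition (syringe pump) to PdCl2(dppf) (15 mol%), AsPh3 (30 mol%), Cs2CO3 (3 equiv), DMF/THF/H2O, 45 °C, final concentration about 1 mM (dppf = 1,1′-bis(diphenylphosphino)ferrocene)
Reagents that add atoms: none
Why: 9-BBN adds to the only monosubstituted alkene, C5=C6, with boron on C6 to give 27; the trisubstituted alkenes, the electron-poor enoate and the alkenyl iodide react far more slowly with this hindered borane at room temperature. Zerovalent palladium formed from PdCl2(dppf) inserts into the C7–I bond with retention, base turns the borane into a borate that transfers the primary C6 alkyl group to divalent palladium, and reductive elimination forms C6–C7 and returns zerovalent palladium; dppf keeps the two carbon ligands cis so that reductive elimination outruns β-hydride elimination, and AsPh3 speeds up transmetalation. The closest known reaction type is the B-alkyl Suzuki–Miyaura macrocyclisation of an ω-alkenyl (E)-2-iodoalk-2-ene, which has been used for carbocycles and macrolides of twelve and more ring atoms. The 14-membered ring is closed end to end, from sp3 C6 to sp2 C7, through a large palladacycle, so only the entropic cost has to be met; this is done by feeding 27 slowly so that its stationary concentration stays low. No stereocentre is formed: C4 is not a reacting centre, and its label changes from S in 26 to R in 28 only through the ranking of C5. The selectivities needed are site selectivity of hydroboration (secured by the single terminal alkene), ring closure over oligomerisation (secured by dilution and by the rigid E alkenes in the chain) and retention of the E geometry at C7=C8 (inherent in oxidative addition and reductive elimination at an alkenyl carbon).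

## Compound list

1 | prop-2-yn-1-ol (propargyl alcohol) | C#CCO | starting material
2 | 1-bromo-3-methylbut-2-ene (prenyl bromide) | CC(C)=CCBr | starting material
3 | alkenylalane, dimethyl{(1E)-3-[(dimethylalumanyl)oxy]-2-methylprop-1-en-1-yl}alumane (not isolated) | C[Al](C)/C=C(\C)CO[Al](C)C | intermediate
4 | (2E)-2,6-dimethylhepta-2,5-dien-1-ol | CC(C)=CC/C=C(\C)CO | intermediate
5 | methyl (triphenyl-λ5-phosphanylidene)acetate | COC(=O)C=P(c1ccccc1)(c1ccccc1)c1ccccc1 | starting material
6 | dienal, (2E)-2,6-dimethylhepta-2,5-dienal (not isolated) | CC(C)=CC/C=C(\C)C=O | intermediate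
7 | methyl (2E,4E)-4,8-dimethylnona-2,4,7-trienoate | COC(=O)/C=C/C(C)=C/CC=C(C)C | intermediate
8 | (2E,4E)-4,8-dimethylnona-2,4,7-trien-1-ol | OC/C=C/C(C)=C/CC=C(C)C | intermediate
9 | (2E,4E)-4,8-dimethylnona-2,4,7-trien-1-yl methyl carbonate | COC(=O)OC/C=C/C(C)=C/CC=C(C)C | intermediate
10 | dimethyl propanedioate (dimethyl malonate) | COC(=O)CC(=O)OC | starting material
11 | dimethyl 2-[(3R,4E)-4,8-dimethylnona-1,4,7-trien-3-yl]propanedioate | COC(=O)C(C(=O)OC)[C@H](/C(C)=C/CC=C(C)C)C=C | intermediate
12 | methyl (3S,4E)-3-ethenyl-4,8-dimethylnona-4,7-dienoate | COC(=O)C[C@H](/C(C)=C/CC=C(C)C)C=C | intermediate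
13 | (3S,4E)-3-ethenyl-4,8-dimethylnona-4,7-dienal | O=CC[C@H](/C(C)=C/CC=C(C)C)C=C | intermediate
14 | pent-3-yn-1-ol | CC#CCCO | starting material
15 | alkenylzirconocene, chlorobis(cyclopentadienyl)[(2E)-5-{[bis(2-methylpropyl)alumanyl]oxy}pent-2-en-2-yl]zirconium (not isolated) | CC(C)C[Al](CC(C)C)OCC/C=C(\C)[Zr](Cl)(C1C=CC=C1)C1C=CC=C1 | intermediate
16 | (3E)-4-iodopent-3-en-1-ol | OCC/C=C(\C)I | intermediate
17 | (2E)-5-chloro-2-iodopent-2-ene | ClCC/C=C(\C)I | intermediate
18 | 5-iodopent-2-yne | CC#CCCI | intermediate
19 | alkylzinc iodide, (pent-3-yn-1-yl)zinc iodide (not isolated) | CC#CCC[Zn]I | intermediate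
20 | (6E)-9-chloro-6-methylnon-6-en-2-yne | CC#CCC/C(C)=C/CCCl | intermediate
21 | alkenylzirconocene, chlorobis(cyclopentadienyl)[(2E,6E)-9-chloro-6-methylnona-2,6-dien-2-yl]zirconium (not isolated) | ClCC/C=C(C)/CC/C=C(\C)[Zr](Cl)(C1C=CC=C1)C1C=CC=C1 | intermediate
22 | (2E,6E)-9-chloro-2-iodo-6-methylnona-2,6-diene | ClCC/C=C(C)/CC/C=C(C)/I | intermediate
23 | diiodide, (2E,6E)-2,9-diiodo-6-methylnona-2,6-diene (not isolated) | ICC/C=C(C)/CC/C=C(C)/I | intermediate
24 | phosphonium iodide, [(5E,9E)-10-iodo-1-methoxy-6-methyl-1-oxoundeca-5,9-dien-2-yl]triphenylphosphonium iodide (not isolated) | COC(=O)C(CC/C=C(C)/CC/C=C(C)/I)[P+](c1ccccc1)(c1ccccc1)c1ccccc1.[I-] | intermediate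
25 | methyl (5E,9E)-10-iodo-6-methyl-2-(triphenyl-λ5-phosphanylidene)undeca-5,9-dienoate | COC(=O)C(CC/C=C(C)/CC/C=C(C)/I)=P(c1ccccc1)(c1ccccc1)c1ccccc1 | intermediate
26 | methyl (2E,5S,6E)-5-ethenyl-2-[(3E,7E)-8-iodo-4-methylnona-3,7-dien-1-yl]-6,10-dimethylundeca-2,6,9-trienoate | COC(=O)/C(CC/C=C(C)/CC/C=C(C)/I)=C/C[C@H](/C(C)=C/CC=C(C)C)C=C | intermediate
27 | B-alkyl-9-BBN, methyl (2E,5R,6E)-5-[2-(9-borabicyclo[3.3.1]nonan-9-yl)ethyl]-2-[(3E,7E)-8-iodo-4-methylnona-3,7-dien-1-yl]-6,10-dimethylundeca-2,6,9-trienoate (not isolated) | COC(=O)/C(CC/C=C(C)/CC/C=C(C)/I)=C/C[C@H](/C(C)=C/CC=C(C)C)CCB1C2CCCC1CCC2 | intermediate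
28 | methyl (1E,4R,7E,11E)-7,11-dimethyl-4-[(2E)-6-methylhepta-2,5-dien-2-yl]cyclotetradeca-1,7,11-triene-1-carboxylate | COC(=O)/C1=C/C[C@H](/C(C)=C/CC=C(C)C)CC/C(C)=C/CC/C(C)=C/CC1 | target

## Step count and least certain steps

Total: 15 steps. Longest linear sequence: 9 steps (steps 1–7, 14, 15, from 1). The second branch takes 7 steps from 14 (steps 8, 9, 11, 12, 13, 14, 15); step 10 is a one-step side branch.

**Step 15 (key step).** The most likely failure is intermolecular coupling outrunning ring closure, so that chain growth dominates. Slow transmetalation of the alkylborane can also lead to protodeboronation or β-hydride elimination, and excess borane can add to a second alkene. The fallback moves the ring closure to C1=C2 and uses the cross-coupling only between two molecules. It sets out from 12 and 22 and rejoins the route at 28. LiAlH4 reduces 12 to (3S,4E)-3-ethenyl-4,8-dimethylnona-4,7-dien-1-ol F1. Hydroboration of F1 with 9-BBN and coupling with 22 under PdCl2(dppf), AsPh3 and Cs2CO3 at normal concentration give the chloro alcohol F2. F2 alkylates the sodium salt of trimethyl phosphonoacetate (NaH, NaI as catalyst, DMF, 60 °C) to the hydroxy phosphonate F3. Dess–Martin oxidation gives the aldehyde F4, and LiCl with DBU in MeCN at high dilution closes the ring by intramolecular Horner–Wadsworth–Emmons olefination to 28. Its weak point is E/Z control at the enoate, which is why it is not the first choice.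

**Step 5.** Attack at the unsubstituted allyl terminus, or weak facial discrimination, may result because the methyl group on C15 crowds the branched position. The fallback sets out from 8 and rejoins at 12. Johnson–Claisen rearrangement of 8 (MeC(OMe)3, catalytic propionic acid, 140 °C) forms the same C3–C4 bond and the same vinyl group by a [3,3] shift, but as the racemate. Preparative chromatography on a chiral stationary phase then separates 12 from its enantiomer, methyl (3R,4E)-3-ethenyl-4,8-dimethylnona-4,7-dienoate F5. It is shorter but loses half the material.

**Step 12.** Incomplete equilibration of the two alkenylzirconium regioisomers would carry an isomeric iodide forward that is hard to remove from a non-polar chain. The fallback fixes the regiochemistry with silicon. It sets out from 17 and rejoins at 22. [4-(Trimethylsilyl)but-3-yn-1-yl]zinc bromide F6 (from commercial (4-bromobut-1-yn-1-yl)trimethylsilane, Zn, LiCl) is coupled with 17 (PdCl2(dppf)) to the silyl enyne F7. Trans-hydroalumination with iBu2AlH in heptane puts aluminium only on the silicon-bearing carbon, and the alanate formed with MeLi is methylated with MeI to the vinylsilane F8, in which silicon stands where iodine is wanted. Iododesilylation with N-iodosuccinimide in hexafluoropropan-2-ol replaces silicon by iodine with retention and gives 22.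

**Step 13.** Substitution at the unactivated homoallylic carbon is slow, and elimination to a diene or incomplete transylidation may take over. The fallback sets out from 22 and rejoins at 26. 22, through 23 formed with NaI, alkylates the sodium salt of trimethyl phosphonoacetate (NaH, DMF) to the phosphonate F9. F9 is condensed with 13 (LiCl, DBU, MeCN; Horner–Wadsworth–Emmons olefination) to 26. A lower E preference than in the Wittig reaction must be accepted and the Z isomer removed.

**Step 1.** Carbometalation of the aluminium alkoxide is slow, and the chelated alkenylalane may transfer poorly to palladium, so protonolysis could compete with coupling. The fallback sets out from 1 and 2 and rejoins at 4. CuI-catalysed coupling (K2CO3, NaI, DMF) gives 6-methylhept-5-en-2-yn-1-ol F10. Hydroxyl-directed trans-hydrostannation ([Cp*RuCl]4, Bu3SnH, CH2Cl2) gives (2Z)-6-methyl-2-(tributylstannyl)hepta-2,5-dien-1-ol F11. Stille-type methylation (MeI, Pd(PPh3)4, copper thiophene-2-carboxylate Cu(O2CC4H3S), [NBu4][Ph2PO2], DMF) replaces tin by methyl with retention and gives 4.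

## Further compounds

F1 | step 15 | (3S,4E)-3-ethenyl-4,8-dimethylnona-4,7-dien-1-ol | OCC[C@H](/C(C)=C/CC=C(C)C)C=C
F2 | step 15 | (3R,6E,10E)-13-chloro-6,10-dimethyl-3-[(2E)-6-methylhepta-2,5-dien-2-yl]trideca-6,10-dien-1-ol | OCC[C@H](/C(C)=C/CC=C(C)C)CC/C(C)=C/CC/C(C)=C/CCCl
F3 | step 15 | methyl (5E,9E,13R)-2-(dimethoxyphosphoryl)-15-hydroxy-6,10-dimethyl-13-[(2E)-6-methylhepta-2,5-dien-2-yl]pentadeca-5,9-dienoate | COC(=O)C(CC/C=C(C)/CC/C=C(C)/CC[C@H](CCO)/C(C)=C/CC=C(C)C)P(=O)(OC)OC
F4 | step 15 | methyl (5E,9E,13R)-2-(dimethoxyphosphoryl)-6,10-dimethyl-13-[(2E)-6-methylhepta-2,5-dien-2-yl]-15-oxopentadeca-5,9-dienoate | COC(=O)C(CC/C=C(C)/CC/C=C(C)/CC[C@H](CC=O)/C(C)=C/CC=C(C)C)P(=O)(OC)OC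
F5 | step 5 | methyl (3R,4E)-3-ethenyl-4,8-dimethylnona-4,7-dienoate | COC(=O)C[C@@H](/C(C)=C/CC=C(C)C)C=C
F6 | step 12 | [4-(trimethylsilyl)but-3-yn-1-yl]zinc bromide | C[Si](C)(C)C#CCC[Zn]Br
F7 | step 12 | [(6E)-9-chloro-6-methylnon-6-en-1-yn-1-yl]trimethylsilane | C[Si](C)(C)C#CCC/C(C)=C/CCCl
F8 | step 12 | [(2E,6E)-9-chloro-6-methylnona-2,6-dien-2-yl]trimethylsilane | ClCC/C=C(C)/CC/C=C(C)/[Si](C)(C)C
F9 | step 13 | methyl (5E,9E)-2-(dimethoxyphosphoryl)-10-iodo-6-methylundeca-5,9-dienoate | COC(=O)C(CC/C=C(C)/CC/C=C(C)/I)P(=O)(OC)OC
F10 | step 1 | 6-methylhept-5-en-2-yn-1-ol | CC(C)=CCC#CCO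
F11 | step 1 | (2Z)-6-methyl-2-(tributylstannyl)hepta-2,5-dien-1-ol | CC(C)=CC/C=C(\[Sn](CCCC)(CCCC)CCCC)CO
A1 | alternative 1 | (3E,7E,11E,14S)-11-(methoxycarbonyl)-3,7-dimethyl-14-[(2E)-6-methylhepta-2,5-dien-2-yl]cyclotetradeca-3,7,11-triene-1-carboxylic acid (C1 unassigned) | COC(=O)/C1=C/C[C@H](/C(C)=C/CC=C(C)C)C(C(=O)O)C/C(C)=C/CC/C(C)=C/CC1
A2 | alternative 1 | methyl (2S,3E,6E,10E,14E)-3,11,15-trimethyl-2-(3-methylbut-2-en-1-yl)-18-oxo-1-oxacyclooctadeca-3,6,10,14-tetraene-7-carboxylate | COC(=O)/C1=C/C/C=C(C)/[C@H](CC=C(C)C)OC(=O)CC/C(C)=C/CC/C(C)=C/CC1
A3 | alternative 2 | methyl (4E,8E,12R)-5,9-dimethyl-12-[(2E)-6-methylhepta-2,5-dien-2-yl]-14-oxocyclotetradeca-4,8-diene-1-carboxylate (C1 unassigned) | COC(=O)C1C(=O)C[C@H](/C(C)=C/CC=C(C)C)CC/C(C)=C/CC/C(C)=C/CC1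
A4 | alternative 2 | methyl (5R,8E,12E)-15-iodo-8,12-dimethyl-5-[(2E)-6-methylhepta-2,5-dien-2-yl]-3-oxopentadeca-8,12-dienoate | COC(=O)CC(=O)C[C@H](/C(C)=C/CC=C(C)C)CC/C(C)=C/CC/C(C)=C/CCI
A5 | alternative 3 | methyl (1E,4R,7E,11E)-7,11-dimethyl-4-[(2E)-6-methylhepta-2,5-dien-2-yl]-5-nitrocyclotetradeca-1,7,11-triene-1-carboxylate (C5 unassigned) | COC(=O)/C1=C/C[C@H](/C(C)=C/CC=C(C)C)C([N+](=O)[O-])C/C(C)=C/CC/C(C)=C/CC1
A6 | alternative 3 | methyl (2E,5R,6E)-2-{(3E,7E)-9-[(methoxycarbonyl)oxy]-4,8-dimethylnona-3,7-dien-1-yl}-6,10-dimethyl-5-(nitromethyl)undeca-2,6,9-trienoate | COC(=O)/C(CC/C=C(C)/CC/C=C(C)/COC(=O)OC)=C/C[C@H](/C(C)=C/CC=C(C)C)C[N+](=O)[O-]
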